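**Plan**

Numbering: ring B = C1–C5 plus spiro C6; ring A = C6–C11 (C7 is the =C–CH3 carbon, C10 the CHBr carbon, C11 the CMe2 carbon).

1. Cuts, in retrosynthetic order: C2–Cl and C3–Br (back to a 2,3-epoxide and the C2=C3 alkene); C3–CH3 (enol triflate of a C3 ketone); C6–C7 (ring A opened to a but-2-ynyl chain); C6–C11 (aryl–CMe2 bond); C10–Br (epoxide); C8–C9 (propynyl + prenyl).
2. Enabling feature: C3 of ring B is para to the spiro carbon C6, so ring B is a reduced para-substituted phenol. An oxygen at C3 makes C6 the nucleophilic ipso carbon, the C7(CH3)=C8 alkene is what a methyl-capped alkyne leaves after 6-endo attack, and the benzylic C11 gem-dimethyl carbon is a Friedel–Crafts retron.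
3. Forward order: the C8–C9 chain is joined first, then C10/C11 are epoxidised and brominated, and phenol is attached at C11. Ring A is then closed onto the phenol ipso carbon, which creates the spiro centre and delivers ring B as a dienone. Ring B is reduced, desymmetrised, methylated and halogenated last.
4. Stereochemistry: C10 comes from a Shi epoxidation followed by SN2 bromide opening and is not touched again. C6 comes from a chiral lithium amide desymmetrisation of the C3 ketone. C2 and C3 come from epoxidation anti to the axial C7, followed by three stereospecific anti events (epoxide opening, bromonium-mediated chlorination with retention, diaxial-to-diequatorial Br/Cl interchange).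

Key step: step 5

Remark: ring B of the spirocycle is taken to sit in the chair with C11 equatorial and C7 axial (its methyl over ring B); in that chair the 2-Cl and 3-Br of the target are both equatorial and the 3-CH3 is axial.

**Route**

Step 1
Reactants: 1 1-bromo-3-methylbut-2-ene (prenyl bromide); 2 prop-1-yn-1-ylmagnesium bromide
Product: 3 2-methylhept-2-en-5-yne
Conditions: CuBr·SMe2 (5 mol %), THF, −20 °C → rt
Reagents that add atoms: none
Why: Copper-catalysed SN2 coupling of an alkynyl Grignard reagent with a primary allylic bromide should give the skipped enyne, attack at the unhindered CH2 terminus being preferred over SN2′ attack at the gem-dimethyl carbon.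

Step 2
Reactants: 3 2-methylhept-2-en-5-yne
Product: 4 (3S)-3-(but-2-yn-1-yl)-2,2-dimethyloxirane
Conditions: ent-Shi ketone (L-series, 30 mol %), Oxone, K2CO3, Bu4NHSO4, MeCN/dimethoxymethane/aq. buffer (pH 10.5), 0 °C
Reagents that add atoms: potassium peroxymonosulfate (Oxone), [K+].[O-]S(=O)(=O)OO
Why: Shi asymmetric epoxidation of a trisubstituted alkene by the chiral dioxirane (spiro transition state) should give the 3S epoxide with the enantiomeric ketone, since the D-fructose catalyst would give 3R; the internal alkyne should be inert.

Step 3
Reactants: 4 (3S)-3-(but-2-yn-1-yl)-2,2-dimethyloxirane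
Product: 5 (3R)-3-bromo-2-methylhept-5-yn-2-ol
Conditions: Li2NiBr4, THF, 0 °C → rt; aq. phosphate buffer work-up
Reagents that add atoms: dilithium tetrabromonickelate, [Li+].[Li+].Br[Ni-2](Br)(Br)Br
Why: SN2 opening of the epoxide by soft bromide at the less substituted carbon (bromohydrin formation) should invert C3 and so set the R C–Br centre that becomes C10 of the target.

Step 4
Reactants: 5 (3R)-3-bromo-2-methylhept-5-yn-2-ol; 6 phenol (5 equiv)
Product: 7 4-[(3R)-3-bromo-2-methylhept-5-yn-2-yl]phenol
Conditions: TfOH (2 mol %), (CF3)2CHOH, 0 °C → rt
Reagents that add atoms: none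
Why: Friedel–Crafts tert-alkylation with loss of water: acid ionises the tertiary carbinol with anchimeric assistance from the neighbouring bromine (bromonium ion) and the para carbon of phenol attacks the tertiary carbon, so the C–Br stereocentre, none of whose bonds is broken, should be retained.

Step 5
Reactants: 7 4-[(3R)-3-bromo-2-methylhept-5-yn-2-yl]phenol
Product: 8 (10R)-10-bromo-7,11,11-trimethylspiro[5.5]undeca-1,4,7-trien-3-one
Conditions: [JohnPhosAu(MeCN)]SbF6 (5 mol %), CH2Cl2, rt
Reagents that add atoms: none
Why: Proposed new method: cationic gold(I) π-activates the alkyne and the phenol ipso carbon (future C6, para to OH) attacks the methyl-bearing alkyne carbon (future C7) anti to gold; loss of the phenolic proton gives the cross-conjugated dienone and the same proton cleaves the C8–Au bond, so the step is an atom-neutral cycloisomerisation. The closest known reaction types are the gold-catalysed ipso-Friedel–Crafts dearomatisation of para-substituted phenols carrying terminal alkynes (5-exo-dig) and the 6-endo-dig gold hydroarylation of internal aryl alkynes; the 6-endo-dig ipso mode on an unactivated methyl-capped alkyne is the untested element. Ring A closes 6-endo-dig, which places the C7=C8 double bond and the C7 methyl as in the target. No new stereocentre arises, because C6 carries two identical dienone arms, and C10 is not involved and keeps its R configuration. The step needs ipso over ortho attack, secured by the para-hydroxyl (the ortho carbons are meta to it), and 6-endo over 5-exo closure, expected because C7 is the better cation-stabilising alkyne terminus (C8 lies β to the C–Br dipole), because the 5-exo alternative would press a tetrasubstituted exocyclic vinylgold against the spiro carbon and the C11 gem-dimethyl group, and because that gem-dimethyl group preorganises the chain.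

Step 6
Reactants: 8 (10R)-10-bromo-7,11,11-trimethylspiro[5.5]undeca-1,4,7-trien-3-one
Product: 10 (10R)-10-bromo-7,11,11-trimethylspiro[5.5]undec-7-en-3-one, via mono-enone 9 (not isolated)
Conditions: [(Ph3P)CuH]6 (3 mol %), H2 (35 bar), t-BuOH, benzene, rt
Reagents that add atoms: none
Why: Copper hydride conjugate reduction (catalytic under hydrogen) is chemoselective for enone C=C bonds over the isolated trisubstituted alkene and the alkyl bromide; both arms should be reduced, so C6 stays non-stereogenic.

Step 7
Reactants: 10 (10R)-10-bromo-7,11,11-trimethylspiro[5.5]undec-7-en-3-one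
Product: 12 (6S,10R)-10-bromo-7,11,11-trimethylspiro[5.5]undeca-2,7-dien-3-yl trifluoromethanesulfonate, via lithium enolate 11 (not isolated)
Conditions: lithium (R,R)-bis(1-phenylethyl)amide (1.2 equiv), LiCl, THF, −78 °C; then Comins' reagent, −78 → −20 °C
Reagents that add atoms: Comins' reagent, FC(F)(F)S(=O)(=O)N(c1ccc(Cl)cn1)S(=O)(=O)C(F)(F)F
Why: Desymmetrising deprotonation of a 4,4-disubstituted cyclohexanone by a chiral lithium amide, followed by O-triflation, should select one of the two CH2 arms and thereby fix C6 as S under reagent control; the (R,R)-amide is chosen by analogy with its sense on 4-substituted cyclohexanones (equatorial C11 in the role of the 4-substituent), and the equatorial C10 bromide has no antiperiplanar hydrogen for E2.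

Step 8
Reactants: 12 (6S,10R)-10-bromo-7,11,11-trimethylspiro[5.5]undeca-2,7-dien-3-yl trifluoromethanesulfonate
Product: 13 (6S,10R)-10-bromo-3,7,11,11-tetramethylspiro[5.5]undeca-2,7-diene
Conditions: Me2CuLi, THF, −15 °C
Reagents that add atoms: lithium dimethylcuprate, [Li+].C[Cu-]C
Why: Cross-coupling of an enol triflate with a Gilman cuprate should replace OTf by CH3 without moving the double bond; the hindered secondary bromide should be inert to the cuprate at this temperature.

Step 9
Reactants: 13 (6S,10R)-10-bromo-3,7,11,11-tetramethylspiro[5.5]undeca-2,7-diene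
Product: 14 (2S,3R,6S,10R)-10-bromo-2,3-epoxy-3,7,11,11-tetramethylspiro[5.5]undec-7-ene (oxygen on the ring B face syn to C11)
Conditions: mCPBA (1.0 equiv), NaHCO3, CH2Cl2, −20 °C
Reagents that add atoms: 3-chloroperoxybenzoic acid, OOC(=O)c1cccc(Cl)c1
Why: Prilezhaev epoxidation; the ring B alkene is less hindered than the ring A alkene flanked by the spiro carbon, and the peracid should attack the face anti to the axial C7 (whose methyl lies over ring B), i.e. syn to C11.

Step 10
Reactants: 14 (2S,3R,6S,10R)-10-bromo-2,3-epoxy-3,7,11,11-tetramethylspiro[5.5]undec-7-ene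
Product: 15 (2R,3R,6S,10R)-2,10-dibromo-3,7,11,11-tetramethylspiro[5.5]undec-7-en-3-ol
Conditions: Li2NiBr4, THF, 0 °C → rt; aq. phosphate buffer work-up
Reagents that add atoms: dilithium tetrabromonickelate, [Li+].[Li+].Br[Ni-2](Br)(Br)Br
Why: trans-Diaxial SN2 opening of the epoxide (Fürst–Plattner rule) by bromide at the secondary C2, anti to oxygen, should give the axial 2-bromide (inversion at C2) and the axial 3-hydroxyl.

Step 11
Reactants: 15 (2R,3R,6S,10R)-2,10-dibromo-3,7,11,11-tetramethylspiro[5.5]undec-7-en-3-ol
Product: 17 (2R,3R,6S,10R)-2,10-dibromo-3-chloro-3,7,11,11-tetramethylspiro[5.5]undec-7-ene, via chlorosulfite ester 16 (not isolated)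
Conditions: SOCl2 (1.5 equiv), Et2O, −30 → 0 °C
Reagents that add atoms: thionyl chloride, ClS(Cl)=O
Why: Deoxychlorination with neighbouring-group participation: the antiperiplanar axial C2 bromine expels the chlorosulfite to a bromonium ion, which chloride opens at the tertiary C3 on the face the oxygen left, giving net retention at C3 (double inversion) and the trans-diaxial 2-bromo-3-chloride.

Step 12
Reactants: 17 (2R,3R,6S,10R)-2,10-dibromo-3-chloro-3,7,11,11-tetramethylspiro[5.5]undec-7-ene
Product: 18 (2S,3S,6S,10R)-3,10-dibromo-2-chloro-3,7,11,11-tetramethylspiro[5.5]undec-7-ene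
Conditions: MeNO2, 60 °C, dark
Reagents that add atoms: none
Why: Thermal diaxial-to-diequatorial 1,2-interchange of a vicinal dihalide (type I dyotropic rearrangement, as known for trans-diaxial steroidal dihalides): bromine moves from C2 to C3 and chlorine from C3 to C2, each on its own face and with inversion at both carbons, driven by relief of the 1,3-diaxial contact between the C2 bromine and C7.

**Compound list**

1 | 1-bromo-3-methylbut-2-ene (prenyl bromide) | CC(C)=CCBr | starting material
2 | prop-1-yn-1-ylmagnesium bromide | CC#C[Mg]Br | starting material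
3 | 2-methylhept-2-en-5-yne | CC#CCC=C(C)C | intermediate
4 | (3S)-3-(but-2-yn-1-yl)-2,2-dimethyloxirane | CC#CC[C@@H]1OC1(C)C | intermediate
5 | (3R)-3-bromo-2-methylhept-5-yn-2-ol | CC#CC[C@@H](Br)C(C)(C)O | intermediate
6 | phenol | Oc1ccccc1 | starting material
7 | 4-[(3R)-3-bromo-2-methylhept-5-yn-2-yl]phenol | CC#CC[C@@H](Br)C(C)(C)c1ccc(O)cc1 | intermediate
8 | (10R)-10-bromo-7,11,11-trimethylspiro[5.5]undeca-1,4,7-trien-3-one | CC1=CC[C@@H](Br)C(C)(C)C12C=CC(=O)C=C2 | intermediate
9 | (10R)-10-bromo-7,11,11-trimethylspiro[5.5]undeca-1,7-dien-3-one (either C6 epimer, not isolated) | CC1=CC[C@@H](Br)C(C)(C)C12CCC(=O)C=C2 | intermediate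
10 | (10R)-10-bromo-7,11,11-trimethylspiro[5.5]undec-7-en-3-one | CC1=CC[C@@H](Br)C(C)(C)C12CCC(=O)CC2 | intermediate
11 | lithium (6S,10R)-10-bromo-7,11,11-trimethylspiro[5.5]undeca-2,7-dien-3-olate (not isolated) | [Li+].CC1=CC[C@@H](Br)C(C)(C)[C@]12CCC([O-])=CC2 | intermediate
12 | (6S,10R)-10-bromo-7,11,11-trimethylspiro[5.5]undeca-2,7-dien-3-yl trifluoromethanesulfonate | CC1=CC[C@@H](Br)C(C)(C)[C@]12CCC(OS(=O)(=O)C(F)(F)F)=CC2 | intermediate
13 | (6S,10R)-10-bromo-3,7,11,11-tetramethylspiro[5.5]undeca-2,7-diene | CC1=CC[C@@H](Br)C(C)(C)[C@]12CCC(C)=CC2 | intermediate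
14 | (2S,3R,6S,10R)-10-bromo-2,3-epoxy-3,7,11,11-tetramethylspiro[5.5]undec-7-ene | CC1=CC[C@@H](Br)C(C)(C)[C@]12CC[C@@]3(C)O[C@H]3C2 | intermediate
15 | (2R,3R,6S,10R)-2,10-dibromo-3,7,11,11-tetramethylspiro[5.5]undec-7-en-3-ol | CC1=CC[C@@H](Br)C(C)(C)[C@]12CC[C@@](C)(O)[C@H](Br)C2 | intermediate
16 | chlorosulfite ester of 15 at the C3 oxygen (not isolated) | CC1=CC[C@@H](Br)C(C)(C)[C@]12CC[C@@](C)(OS(Cl)=O)[C@H](Br)C2 | intermediate
17 | (2R,3R,6S,10R)-2,10-dibromo-3-chloro-3,7,11,11-tetramethylspiro[5.5]undec-7-ene | CC1=CC[C@@H](Br)C(C)(C)[C@]12CC[C@@](C)(Cl)[C@H](Br)C2 | intermediate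
18 | (2S,3S,6S,10R)-3,10-dibromo-2-chloro-3,7,11,11-tetramethylspiro[5.5]undec-7-ene | CC1=CC[C@@H](Br)C(C)(C)[C@]12CC[C@](C)(Br)[C@@H](Cl)C2 | target

**Step count and risks**

Total steps: 12. Longest linear sequence: 12 steps (from 1).

Steps most likely to fail:

1. Step 5. The ring may close through the other alkyne carbon (5-exo-dig, giving a spiro[4.5] skeleton), or the dienone may undergo acid-promoted dienone–phenol rearrangement under the cationic catalyst. The fallback fixes the reacting carbon beforehand and uses radical chemistry. It sets out from 7: hydrozirconation with Schwartz's reagent (2.2 equiv, THF) and iodinolysis should place iodine on the methyl-bearing alkyne carbon and give 4-[(3R,5E)-3-bromo-6-iodo-2-methylhept-5-en-2-yl]phenol F1. The vinyl radical generated from F1 by visible-light photoredox catalysis (fac-Ir(ppy)3, 2,6-lutidine, MeCN, blue light) should close 6-exo onto the ipso carbon, the known radical dearomative ipso-spirocyclisation mode of arene-tethered vinyl radicals. Oxidation of the cyclohexadienyl radical with loss of the phenolic proton brings the material back to the route at 8.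

2. Step 12. Heating may cause loss of hydrogen halide from the tertiary centre, or the interchange may be too slow or not favour the diequatorial isomer far enough. The fallback replaces the thermal, concerted interchange of isolated 17 by a reversible ionic route. It sets out from 15 and skips 17: chlorotrimethylsilane with catalytic zinc chloride in CH2Cl2 should ionise the tertiary C3 centre with bromine participation again and again, so that chloride return at C2 of the bridged bromonium ion can drain the material to the diequatorial isomer, which rejoins the route at 18. This fallback makes no new compound (F0).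

3. Step 7. The chiral base may discriminate poorly between the two CH2 arms, because the axial α-hydrogens lie under the C7 methyl, or it may deprotonate in the opposite sense. The fallback moves the desymmetrisation to the dienone and makes the enolate regiospecifically. It sets out from 8: an ene-reductase (Old Yellow Enzyme family, NADPH recycling with glucose dehydrogenase) should reduce one of the two dienone C=C bonds selectively, as known for 4,4-disubstituted cyclohexa-2,5-dienones, and give (6S,10R)-10-bromo-7,11,11-trimethylspiro[5.5]undeca-1,7-dien-3-one F2. Conjugate reduction of F2 with L-Selectride (THF, −78 °C) should form enolate 11 on the arm that still carries the double bond, and trapping with Comins' reagent returns to the route at 12.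

Further compounds
F1 | step 5 | 4-[(3R,5E)-3-bromo-6-iodo-2-methylhept-5-en-2-yl]phenol | C/C(I)=C\C[C@@H](Br)C(C)(C)c1ccc(O)cc1
F0 | step 12 | none | none
F2 | step 7 | (6S,10R)-10-bromo-7,11,11-trimethylspiro[5.5]undeca-1,7-dien-3-one | CC1=CC[C@@H](Br)C(C)(C)[C@]12CCC(=O)C=C2
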